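**Plan**
- Atom numbers follow the hexacosanolide chain: C1 is the lactone carbonyl, C22 the ketone, C26 the OCH2 carbon.
- Retrosynthesis cuts, in order: (i) C3–C4, by a radical ring closure, which opens the 27-membered lactone to an open-chain ω-iodoalkyl acrylate; (ii) the acyl C1–O26 bond (acrylate ester); (iii) C21–C22, by alkylation of C6-lithiated 3,4-dihydro-2H-pyran, whose ring temporarily masks the C22 ketone and the C26 hydroxyl.
- Enabling feature: the lactone segment O26–C1(=O)–C2H2–C3H2 is a saturated acrylate ester. With C2=C3 restored, C3 is the unsubstituted acrylate β-carbon and C4 a primary C–I carbon. These two electrophilic carbons are joined through a C4 radical (reductive union of like polarity).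
- Forward: the C23 chain is joined at C21–C22, O26 is acrylated, and the only ring, the 27-membered macrolactone, closes last. The iodine activator is lost in the ring closure itself, so no helper group remains to be removed.
- Stereochemistry: the target has no stereocentre and no C=C, so nothing has to be controlled.

Key step: step 4

Remark: 1,18-octadecanediol is assumed to be purchasable; it would otherwise come in one step from octadecanedioic acid by LiAlH4 reduction.

**Step 1**
Reactants: 1 1,18-octadecanediol
Product: 2 1,18-diiodooctadecane
Conditions: PPh3, I2, imidazole, THF/CH2Cl2, 0 °C → rt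
Reagents that add atoms: iodine, II
Why: Appel-type iodination under Garegg–Samuelsson conditions activates both primary hydroxyls as alkoxyphosphonium ions, which iodide displaces by SN2; this is reliable for unhindered primary alcohols.

**Step 2**
Reactants: 3 3,4-dihydro-2H-pyran; 2 1,18-diiodooctadecane
Product: 6 1-hydroxy-23-iodotricosan-5-one, via 6-lithio-3,4-dihydro-2H-pyran 4 (not isolated), via 6-(18-iodooctadecyl)-3,4-dihydro-2H-pyran 5 (not isolated)
Conditions: t-BuLi (1.0 equiv), 3 (1.3 equiv), THF/pentane, −78 → 0 °C; then 2 (3 equiv, excess recovered), THF, 0 °C → rt; then 1 M HCl, THF/H2O, rt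
Reagents that add atoms: water, O
Why: The vinylic C–H next to the ring oxygen of 3 is lithiated to an α-alkoxyvinyllithium (acyl-anion equivalent) that is alkylated by SN2 at one primary C–I of 2, the excess of 2 holding the reaction at mono-substitution, and dilute acid then hydrolyses the enol ether to the δ-hydroxy ketone (umpolung alkylation of a lithiated enol ether followed by enol ether hydrolysis).

**Step 3**
Reactants: 6 1-hydroxy-23-iodotricosan-5-one; 7 acryloyl chloride
Product: 8 23-iodo-5-oxotricosyl prop-2-enoate
Conditions: i-Pr2NEt, CH2Cl2, 0 °C (trace BHT)
Reagents that add atoms: none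
Why: O-Acylation of an unhindered primary alcohol by an acid chloride with a hindered amine base (nucleophilic acyl substitution) is fast at 0 °C and should leave the ketone and the primary iodide untouched.

**Step 4**
Reactants: 8 23-iodo-5-oxotricosyl prop-2-enoate
Product: 9 22-keto-26-hexacosanolide (1-oxacycloheptacosane-2,23-dione)
Conditions: Bu3SnH (1.2 equiv, syringe pump), AIBN (cat.), PhH, reflux, substrate about 2 mM
Reagents that add atoms: none
Why: Bu3Sn• (from Bu3SnH/AIBN) abstracts iodine from C4 of 8, the nucleophilic primary alkyl radical adds to the unsubstituted β-carbon C3 of the electron-poor acrylate, and the resulting α-ester radical at C2 takes hydrogen from Bu3SnH to carry the chain. The closest known reaction type is the intramolecular Giese addition used in tin hydride radical macrocyclisation of ω-iodoalkyl acrylates to macrolides. The single ring closes in the 27-endo-trig mode; the 26-exo attack at the substituted α-carbon C2 is disfavoured sterically and by polarity. No stereocentre is formed. The step needs ring closure to outrun direct reduction of the C4 radical and intermolecular addition, which the polarity-matched radical/acceptor pair, the unstrained large ring, millimolar dilution and slow hydride addition (low Sn–H concentration) should secure. Chemoselectivity rests on iodine abstraction being much faster than stannyl radical addition to the acrylate and on the isolated C22 ketone being inert to alkyl radicals.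

**Compound list**
1 | 1,18-octadecanediol | OCCCCCCCCCCCCCCCCCCO | starting material
2 | 1,18-diiodooctadecane | ICCCCCCCCCCCCCCCCCCI | intermediate
3 | 3,4-dihydro-2H-pyran | C1=COCCC1 | starting material
4 | 6-lithio-3,4-dihydro-2H-pyran | [Li]C1=CCCCO1 | intermediate
5 | 6-(18-iodooctadecyl)-3,4-dihydro-2H-pyran | ICCCCCCCCCCCCCCCCCCC1=CCCCO1 | intermediate
6 | 1-hydroxy-23-iodotricosan-5-one | OCCCCC(=O)CCCCCCCCCCCCCCCCCCI | intermediate
7 | acryloyl chloride (prop-2-enoyl chloride) | C=CC(=O)Cl | starting material
8 | 23-iodo-5-oxotricosyl prop-2-enoate | C=CC(=O)OCCCCC(=O)CCCCCCCCCCCCCCCCCCI | intermediate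
9 | 22-keto-26-hexacosanolide (1-oxacycloheptacosane-2,23-dione) | O=C1CCCCCCCCCCCCCCCCCCCCC(=O)OCCCC1 | target

**Step count**
Total steps: 4. Longest linear sequence: 4 (1 → 2 → 6 → 8 → 9).

**Steps most likely to fail**

1. Step 4. Hydrogen transfer to the open-chain C4 radical and intermolecular radical addition (telomerisation) may outrun the slow 27-membered ring closure. Fallback (sets out from 6, returns at 9): the ring would be closed at the ester C1–O26 bond instead. Intermolecular Giese addition of the radical from 6 to excess methyl acrylate (Bu3SnH, AIBN, PhH, 80 °C) should give methyl 26-hydroxy-22-oxohexacosanoate F1. Saponification (LiOH, THF/H2O) should give 26-hydroxy-22-oxohexacosanoic acid F2. Yamaguchi macrolactonisation (2,4,6-trichlorobenzoyl chloride, Et3N, THF; then slow addition to DMAP in refluxing toluene at high dilution) should pass through 26-hydroxy-22-oxohexacosanoic 2,4,6-trichlorobenzoic anhydride F3 and give 9.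

2. Step 2. Double substitution of the diiodide, β-elimination or iodine–lithium exchange in place of SN2 alkylation, and poor solubility of the long-chain diiodide at low temperature may erode the mono-alkylation. Fallback (sets out from 1, returns at 6): the polarity at C21–C22 is reversed and the chain ends are differentiated from the start. Monochlorination of 1 (conc. HCl, toluene, reflux) should give 18-chlorooctadecan-1-ol F4. Appel bromination (CBr4, PPh3, CH2Cl2) should give 1-bromo-18-chlorooctadecane F5. Magnesium insertion at the C–Br bond (Mg, THF) should give (18-chlorooctadecyl)magnesium bromide F6. Single addition of F6 to δ-valerolactone (THF, −78 °C, then aq. NH4Cl) should give 23-chloro-1-hydroxytricosan-5-one F7. Finkelstein exchange (NaI, 2-butanone, reflux) should then give 6.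

3. Step 3. Conjugate addition of chloride or amine to the acrylate and radical polymerisation during acylation and isolation may consume the ester. Fallback (sets out from 6, returns at 8): the acrylate is introduced in masked form. Acylation of 6 with 3-chloropropanoyl chloride (pyridine, CH2Cl2, 0 °C) should give 23-iodo-5-oxotricosyl 3-chloropropanoate F8. E1cB elimination of HCl (Et3N, CH2Cl2, rt) should then unveil the double bond and give 8.

**Further compounds**
F1 | step 4 | methyl 26-hydroxy-22-oxohexacosanoate | COC(=O)CCCCCCCCCCCCCCCCCCCCC(=O)CCCCO
F2 | step 4 | 26-hydroxy-22-oxohexacosanoic acid | OC(=O)CCCCCCCCCCCCCCCCCCCCC(=O)CCCCO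
F3 | step 4 | 26-hydroxy-22-oxohexacosanoic 2,4,6-trichlorobenzoic anhydride | OCCCCC(=O)CCCCCCCCCCCCCCCCCCCCC(=O)OC(=O)c1c(Cl)cc(Cl)cc1Cl
F4 | step 2 | 18-chlorooctadecan-1-ol | OCCCCCCCCCCCCCCCCCCCl
F5 | step 2 | 1-bromo-18-chlorooctadecane | BrCCCCCCCCCCCCCCCCCCCl
F6 | step 2 | (18-chlorooctadecyl)magnesium bromide | ClCCCCCCCCCCCCCCCCCC[Mg]Br
F7 | step 2 | 23-chloro-1-hydroxytricosan-5-one | OCCCCC(=O)CCCCCCCCCCCCCCCCCCCl
F8 | step 3 | 23-iodo-5-oxotricosyl 3-chloropropanoate | ClCCC(=O)OCCCCC(=O)CCCCCCCCCCCCCCCCCCI
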